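**Retrosynthetic overview**
1. Target 14 ⇐ trans,trans-triester 13 by one global DIBAL-H reduction (three esters to three CH2OH, aryl pivalate cleaved).
2. 13 ⇐ bis(aryldiazoacetate) 11 by a twofold Rh(II)-carbene 1,5-C–H insertion that closes both dihydrofuran rings in one operation and sets both C2 centres, then C3 epimerisation to trans in the same flask.
3. 11 ⇐ bis(aryl iodide) 9 by a twofold Pd-catalysed coupling with ethyl diazoacetate.
4. 9 ⇐ two Mitsunobu etherifications joining three vanillin-derived arenes: ethyl 5-iodoferulate 3, 5-iodovanillin 1 and O-pivaloyl vanillyl alcohol 6.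
5. Ring order: the three benzene rings are bought; the two dihydrofuran rings form together in step 7.

Assumption: 5-iodovanillin, vanillyl alcohol, Ph3P=CHCO2Et, pivaloyl chloride, ethyl diazoacetate and Rh2(S-PTTL)4 are taken as commercial; the sense of induction (S-catalyst gives 2R) is assigned by analogy with the single-insertion cases and has not been verified on this substrate.

**Step 1**
Reactants: 1 5-iodovanillin; 2 ethyl (triphenylphosphoranylidene)acetate
Product: 3 ethyl (E)-3-(4-hydroxy-3-iodo-5-methoxyphenyl)prop-2-enoate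
Conditions: 2 (2 equiv), toluene, 90 °C
Reagents that add atoms: ethyl (triphenylphosphoranylidene)acetate, CCOC(=O)C=P(c1ccccc1)(c1ccccc1)c1ccccc1
Why: Wittig olefination with a stabilised ylide gives the E-cinnamate and tolerates the free phenol, as with vanillin itself.

**Step 2**
Reactants: 4 vanillyl alcohol; 5 pivaloyl chloride
Product: 6 4-(hydroxymethyl)-2-methoxyphenyl 2,2-dimethylpropanoate
Conditions: PivCl (1.05 equiv), 1 M aq. NaOH, THF, 0 °C
Reagents that add atoms: pivaloyl chloride, CC(C)(C)C(Cl)=O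
Why: Schotten–Baumann acylation, in which only the phenoxide (pKa about 10) is present as an anion, so the phenol is acylated and the benzylic alcohol is left free.

**Step 3**
Reactants: 1 5-iodovanillin; 6 4-(hydroxymethyl)-2-methoxyphenyl 2,2-dimethylpropanoate
Product: 7 4-[(4-formyl-2-iodo-6-methoxyphenoxy)methyl]-2-methoxyphenyl 2,2-dimethylpropanoate
Conditions: PPh3, DIAD, THF, 0 °C to rt
Reagents that add atoms: none
Why: Mitsunobu etherification, in which the acidic phenol of 1 (pKa about 7) displaces the activated benzylic alcohol of 6 under neutral conditions that leave the aldehyde and the pivalate alone.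

**Step 4**
Reactants: 7 aldehyde ether
Product: 8 4-{[4-(hydroxymethyl)-2-iodo-6-methoxyphenoxy]methyl}-2-methoxyphenyl 2,2-dimethylpropanoate
Conditions: NaBH4, THF/EtOH, 0 °C, 20 min
Reagents that add atoms: none
Why: Borohydride reduction of the aryl aldehyde is much faster than attack on the hindered aryl pivalate or the aryl iodide.

**Step 5**
Reactants: 8 benzylic alcohol; 3 ethyl 5-iodoferulate
Product: 9 ethyl (E)-3-{3-iodo-4-[(3-iodo-5-methoxy-4-{[3-methoxy-4-(pivaloyloxy)phenyl]methoxy}phenyl)methoxy]-5-methoxyphenyl}prop-2-enoate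
Conditions: PPh3, DIAD, THF, 0 °C to rt
Reagents that add atoms: none
Why: A second Mitsunobu etherification, with the acidic iodoferulate phenol as nucleophile and the electron-rich benzylic alcohol as electrophile, joins the third arene without base.

**Step 6**
Reactants: 9 bis(aryl iodide); 10 ethyl diazoacetate
Product: 11 ethyl (E)-3-{3-(1-diazo-2-ethoxy-2-oxoethyl)-4-[(3-(1-diazo-2-ethoxy-2-oxoethyl)-5-methoxy-4-{[3-methoxy-4-(pivaloyloxy)phenyl]methoxy}phenyl)methoxy]-5-methoxyphenyl}prop-2-enoate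
Conditions: 10 (3 equiv), Pd(PPh3)4 (10 mol%), Ag2CO3 (1.0 equiv), Et3N (2.6 equiv), toluene, rt, dark
Reagents that add atoms: ethyl diazoacetate, CCOC(=O)C=[N+]=[N-]
Why: Pd-catalysed cross-coupling of aryl iodides with the C–H bond of ethyl diazoacetate (oxidative addition, deprotonative palladation of the diazo carbon, reductive elimination) installs both aryldiazoacetates at rt with the diazo group retained.

**Step 7**
Reactants: 11 bis(aryldiazoacetate)
Product: 13 trans,trans-triester (2R,3R,2'R,3'R), via cis-cis triester 12 (not isolated)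
Conditions: Rh2(S-PTTL)4 (4 mol%), toluene, slow addition of 11 (0.01 M final), −60 °C to rt; then DBU (3 equiv), rt to 40 °C
Reagents that add atoms: none
Why: Proposed new method: a twofold run of the Rh(II)-carboxylate-catalysed intramolecular 1,5-C–H insertion of an aryldiazoacetate into a benzylic ether C–H bond (closest known type: the single insertion that gives cis-2-aryl-2,3-dihydrobenzofuran-3-carboxylates with Rh2(S-PTTL)4), in which each Rh carbene takes the enantiotopic OCH2Ar hydrogen selected by the S-catalyst so that both C2 centres form as R in the cis (2R,3S) rings of 12, two catalyst-controlled events turn most of the minor enantiomer into a separable diastereomer, and DBU then epimerises only the ester-bearing C3 centres through their enolates to the thermodynamic trans (2R,3R) rings while C2 stays fixed because retro-5-endo ring opening is stereoelectronically disfavoured.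

**Step 8**
Reactants: 13 trans,trans-triester
Product: 14 target, 4-[(2R,3S)-3-(hydroxymethyl)-5-{(2R,3S)-3-(hydroxymethyl)-5-[(E)-3-hydroxyprop-1-enyl]-7-methoxy-2,3-dihydro-1-benzofuran-2-yl}-7-methoxy-2,3-dihydro-1-benzofuran-2-yl]-2-methoxyphenol
Conditions: DIBAL-H (12 equiv), CH2Cl2, −78 °C to 0 °C; aq. Rochelle salt
Reagents that add atoms: none
Why: DIBAL-H ester reduction takes the two ring esters to CH2OH, reduces the enoate 1,2 to the E-allylic alcohol and cleaves the aryl pivalate reductively, without touching C2 or C3 (the 3R to 3S change is only a CIP priority change).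

**Compound list**
1 | 5-iodovanillin (4-hydroxy-3-iodo-5-methoxybenzaldehyde) | COc1cc(C=O)cc(I)c1O | starting material
2 | ethyl (triphenylphosphoranylidene)acetate | CCOC(=O)C=P(c1ccccc1)(c1ccccc1)c1ccccc1 | starting material
3 | ethyl (E)-3-(4-hydroxy-3-iodo-5-methoxyphenyl)prop-2-enoate | CCOC(=O)/C=C/c1cc(I)c(O)c(OC)c1 | intermediate
4 | vanillyl alcohol | COc1cc(CO)ccc1O | starting material
5 | pivaloyl chloride | CC(C)(C)C(Cl)=O | starting material
6 | 4-(hydroxymethyl)-2-methoxyphenyl 2,2-dimethylpropanoate | COc1cc(CO)ccc1OC(=O)C(C)(C)C | intermediate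
7 | 4-[(4-formyl-2-iodo-6-methoxyphenoxy)methyl]-2-methoxyphenyl 2,2-dimethylpropanoate | COc1cc(COc2c(I)cc(C=O)cc2OC)ccc1OC(=O)C(C)(C)C | intermediate
8 | 4-{[4-(hydroxymethyl)-2-iodo-6-methoxyphenoxy]methyl}-2-methoxyphenyl 2,2-dimethylpropanoate | COc1cc(COc2c(I)cc(CO)cc2OC)ccc1OC(=O)C(C)(C)C | intermediate
9 | bis(aryl iodide) triaryl diether (name in step 5) | CCOC(=O)/C=C/c1cc(I)c(OCc2cc(I)c(OCc3ccc(OC(=O)C(C)(C)C)c(OC)c3)c(OC)c2)c(OC)c1 | intermediate
10 | ethyl diazoacetate | CCOC(=O)C=[N+]=[N-] | starting material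
11 | bis(aryldiazoacetate) (name in step 6) | CCOC(=O)/C=C/c1cc(C(=[N+]=[N-])C(=O)OCC)c(OCc2cc(C(=[N+]=[N-])C(=O)OCC)c(OCc3ccc(OC(=O)C(C)(C)C)c(OC)c3)c(OC)c2)c(OC)c1 | intermediate
12 | cis,cis-triester: ethyl (2R,3S)-5-{(2R,3S)-3-(ethoxycarbonyl)-5-[(E)-3-ethoxy-3-oxoprop-1-enyl]-7-methoxy-2,3-dihydro-1-benzofuran-2-yl}-7-methoxy-2-[3-methoxy-4-(pivaloyloxy)phenyl]-2,3-dihydro-1-benzofuran-3-carboxylate | COc1cc([C@@H]2Oc3c(OC)cc([C@@H]4Oc5c(OC)cc(/C=C/C(=O)OCC)cc5[C@@H]4C(=O)OCC)cc3[C@@H]2C(=O)OCC)ccc1OC(=O)C(C)(C)C | intermediate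
13 | trans,trans-triester: the (2R,3R,2'R,3'R) C3-epimer of 12 | COc1cc([C@@H]2Oc3c(OC)cc([C@@H]4Oc5c(OC)cc(/C=C/C(=O)OCC)cc5[C@H]4C(=O)OCC)cc3[C@H]2C(=O)OCC)ccc1OC(=O)C(C)(C)C | intermediate
14 | CNP0250921.1 (name in step 8) | COc1cc([C@@H]2Oc3c(OC)cc([C@@H]4Oc5c(OC)cc(/C=C/CO)cc5[C@H]4CO)cc3[C@H]2CO)ccc1O | target

**Count**
Total steps: 8. Longest linear sequence: 7 (steps 2 to 8, from vanillyl alcohol); step 1 is a one-step branch that joins at step 5.

**Steps most likely to fail**

Step 7 (twofold insertion). The two carbene sites in one molecule may interfere (carbene/diazo coupling to a medium-ring alkene or azine), or the second event may be poorly selective. The fallback builds the rings one at a time and sets out from 7. Pd(PPh3)4/Ag2CO3/Et3N coupling of 7 with 10 gives the mono-diazo aldehyde F1. Rh2(S-PTTL)4 in toluene at −60 °C closes ring A to the cis ester aldehyde F2, which is epimerised in the flask with DBU to the trans ester aldehyde F3. NaBH4 gives the benzylic alcohol F4. Mitsunobu etherification with 3 gives the aryl iodide F5. A second Pd coupling with 10 gives the diazo ester F6. Rh2(S-PTTL)4 then closes the second ring to the trans/cis triester F7, which DBU epimerises in the flask, and the route is rejoined at 13.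

Step 6 (twofold Pd coupling with ethyl diazoacetate at two ortho-alkoxy aryl iodides). The fallback separates C–C bond formation from diazo installation and sets out from 9. A twofold Pd-catalysed α-arylation with the Reformatsky reagent BrZnCH2CO2Et (Pd(dba)2/Q-Phos, THF, rt) gives the bis(arylacetate) F8. A twofold Regitz diazo transfer (p-ABSA, DBU, MeCN, 0 °C to rt) returns to the route at 11.

Step 5 (Mitsunobu with a di-ortho-substituted phenol and a large benzylic alcohol). The fallback swaps the redox condensation for an SN2 alkylation and sets out from 8. Appel bromination (CBr4, PPh3, CH2Cl2, 0 °C) gives the benzylic bromide F9. Williamson etherification with 3 (K2CO3, DMF, rt) returns to the route at 9.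

**Further compounds**
F1 | step 7 | ethyl 2-diazo-2-{5-formyl-3-methoxy-2-[(3-methoxy-4-pivaloyloxyphenyl)methoxy]phenyl}acetate | COc1cc(COc2c(C(=[N+]=[N-])C(=O)OCC)cc(C=O)cc2OC)ccc1OC(=O)C(C)(C)C
F2 | step 7 | ethyl (2R,3S)-5-formyl-7-methoxy-2-[3-methoxy-4-(pivaloyloxy)phenyl]-2,3-dihydro-1-benzofuran-3-carboxylate (cis) | COc1cc([C@@H]2Oc3c(OC)cc(C=O)cc3[C@@H]2C(=O)OCC)ccc1OC(=O)C(C)(C)C
F3 | step 7 | ethyl (2R,3R)-5-formyl-7-methoxy-2-[3-methoxy-4-(pivaloyloxy)phenyl]-2,3-dihydro-1-benzofuran-3-carboxylate (trans) | COc1cc([C@@H]2Oc3c(OC)cc(C=O)cc3[C@H]2C(=O)OCC)ccc1OC(=O)C(C)(C)C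
F4 | step 7 | ethyl (2R,3R)-5-(hydroxymethyl)-7-methoxy-2-[3-methoxy-4-(pivaloyloxy)phenyl]-2,3-dihydro-1-benzofuran-3-carboxylate | COc1cc([C@@H]2Oc3c(OC)cc(CO)cc3[C@H]2C(=O)OCC)ccc1OC(=O)C(C)(C)C
F5 | step 7 | ethyl (2R,3R)-5-({4-[(E)-3-ethoxy-3-oxoprop-1-enyl]-2-iodo-6-methoxyphenoxy}methyl)-7-methoxy-2-[3-methoxy-4-(pivaloyloxy)phenyl]-2,3-dihydro-1-benzofuran-3-carboxylate | COc1cc([C@@H]2Oc3c(OC)cc(COc4c(I)cc(/C=C/C(=O)OCC)cc4OC)cc3[C@H]2C(=O)OCC)ccc1OC(=O)C(C)(C)C
F6 | step 7 | ethyl (2R,3R)-5-({2-(1-diazo-2-ethoxy-2-oxoethyl)-4-[(E)-3-ethoxy-3-oxoprop-1-enyl]-6-methoxyphenoxy}methyl)-7-methoxy-2-[3-methoxy-4-(pivaloyloxy)phenyl]-2,3-dihydro-1-benzofuran-3-carboxylate | COc1cc([C@@H]2Oc3c(OC)cc(COc4c(C(=[N+]=[N-])C(=O)OCC)cc(/C=C/C(=O)OCC)cc4OC)cc3[C@H]2C(=O)OCC)ccc1OC(=O)C(C)(C)C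
F7 | step 7 | triester with trans (2R,3R) guaiacyl-bearing ring and cis (2R,3S) cinnamate-bearing ring, the mono-C3-epimer of 13 | COc1cc([C@@H]2Oc3c(OC)cc([C@@H]4Oc5c(OC)cc(/C=C/C(=O)OCC)cc5[C@@H]4C(=O)OCC)cc3[C@H]2C(=O)OCC)ccc1OC(=O)C(C)(C)C
F8 | step 6 | ethyl (E)-3-{3-(2-ethoxy-2-oxoethyl)-4-[(3-(2-ethoxy-2-oxoethyl)-5-methoxy-4-{[3-methoxy-4-(pivaloyloxy)phenyl]methoxy}phenyl)methoxy]-5-methoxyphenyl}prop-2-enoate | CCOC(=O)/C=C/c1cc(CC(=O)OCC)c(OCc2cc(CC(=O)OCC)c(OCc3ccc(OC(=O)C(C)(C)C)c(OC)c3)c(OC)c2)c(OC)c1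
F9 | step 5 | 4-{[4-(bromomethyl)-2-iodo-6-methoxyphenoxy]methyl}-2-methoxyphenyl 2,2-dimethylpropanoate | COc1cc(COc2c(I)cc(CBr)cc2OC)ccc1OC(=O)C(C)(C)C
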